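The red run is charged with 24 mM of electrophile and the violet run with 15 mM, yet at 15.0 min red holds 7.99 mM of target and violet 7.48 mM. Both runs carry the same nucleophile and free base, so in these two runs the target follows the nucleophile rather than the electrophile.

the same everywhere: free base 16.5 mM

|  | electrophile | nucleophile | remark | time |
|---|---|---|---|---|
| violet | 15 mM | 11 mM | run made earlier |  |
| red | 24 mM | 11 mM | run made earlier |  |
| flask | 11 mM | 11.0 mM |  | 50 min |

| run | time / min | electrophile / % | target / % |
|---|---|---|---|
| violet | 15.0 | 50.8 | 49.9 |
| violet | 30.0 | 46.3 | 53.1 |
| violet | 50.0 | 42.4 | 57.8 |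
| violet | 60.0 | 41.1 | 58.4 |
| red | 15.0 | 66.2 | 33.3 |
| red | 30.0 | 63.6 | 36.7 |
| red | 50.0 | 61.0 | 38.0 |
| red | 60.0 | 59.6 | 39.5 |

(scatter of a reading: 0.5 percentage points)

- part of the electrophile that has reacted at 50 min
- share of the unused nucleophile that is free and not bound as protonated nucleophile, at 50 min

- the numbers in the tables scatter with a standard deviation of 0.5 percentage points
- the earlier runs do not show how much of nucleophile is bound; that part of a forecast is a guess

I follow the violet run in slow motion. In the first instants, before any reading, electrophile and nucleophile meet, and by 15.0 min the violet run has made the 7.48 mM of target. In the middle stretch, up to 50.0 min, it gains just 1.18 mM, although 7.62 mM of electrophile stood there at the start of that stretch. At the end of that stretch I compare the target made with the nucleophile charged.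

So I carry one number, the turnout φ, the target made per nucleophile charged by 50 min: 78.8 % in violet and 82.9 % in red. The flask has less electrophile than violet, so I place its φ below violet's and its c, the part of the electrophile reacted, below 78.8 %. The free share can't be read from these runs.

The forecast, holding that “the nucleophile is being shut down”, gives 70 % reacted and 15 % free, and its c lies under my ceiling.

The flask gives 72.0 % reacted and 0.216 % free.

    nucleophile + acid set free ⇌ protonated nucleophile, settled at all times (K = 3.00 × 10⁵ M⁻¹)
    electrophile → decomposition product (k = 3.20 × 10⁻⁶ s⁻¹)
    electrophile + nucleophile → acid set free + target (k = 13.0 M⁻¹ s⁻¹)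
    acid set free + free base ⇌ salt of the base (K = 160 M⁻¹, k = 1.70 M⁻¹ s⁻¹)

The two part on the free share: at 50.0 min the flask holds 3.11 mM as protonated nucleophile. The flask's φ is 71.6 %, below the 78.8 % read in violet. A neighbouring flask is charged like the flask but with 19 mM of nucleophile. The flask's φ reckons 13.6 mM of target there, more than the 11 mM of electrophile charged, so by this reckoning electrophile is the limiting reagent of the neighbouring flask. That neighbour reaches 98.1 %, with 1.85 % of its electrophile left at 50.0 min.

The runs are simulated for an exercise, noise included.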